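(The numbers in the tables are calculated from invented constants; noise was put on by code.)

In a one-step world L + J → X, with Q and temperature held, the rate depends on the L and J present and not on what the flask has been through, so a used flask and a fresh flask with the same L and J go on alike. Tuesday's and Monday's runs are such a pair: once 40.0% of Tuesday's L has turned, Tuesday's flask holds the L and J that Monday's flask was charged with, and differs from it by 0.120 M of X.

| setting | Tuesday's | Monday's | Sunday's | Friday's | Thursday's |
|---|---|---|---|---|---|
| L | 0.300 M | 0.180 M | 0.150 M | 0.300 M | 0.300 M |
| J | 0.900 M | 0.780 M | 0.900 M | 1.80 M | 0.450 M |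
| Q | 0.00150 M | 0.00150 M | 0.00150 M | 0.00150 M | 4.90 × 10⁻⁴ M |
| time |  |  |  |  | 58 min |

| Tuesday's run: time / min | Tuesday's run: [X] / M | Monday's run: time / min | Monday's run: [X] / M | Sunday's run: time / min | Sunday's run: [X] / M | Friday's run: time / min | Friday's run: [X] / M |
|---|---|---|---|---|---|---|---|
| 12 | 0.0981 | 12 | 0.0699 | 12 | 0.0610 | 12 | 0.1018 |
| 23 | 0.1387 | 23 | 0.1026 | 23 | 0.0873 | 23 | 0.1458 |
| 35 | 0.1724 | 35 | 0.1202 | 35 | 0.1115 | 35 | 0.1714 |
| 46 | 0.1925 | 46 | 0.1333 | 46 | 0.1168 | 46 | 0.1969 |
| 58 | 0.2167 | 58 | 0.1422 | 58 | 0.1248 | 58 | 0.2123 |

(each reading ± 0.002 M)

- order of the initial rate in [J], near the charge of the Tuesday's run, the rate being that where two percent of its L are X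
- order of the initial rate in [L], near the charge of the Tuesday's run, the rate being that where two percent of its L are X (one fixed amount of X, the same in the runs compared)
- the Monday's run starts with 0.120 M less of L and of J than the Tuesday's run, and with no X. Compared where both hold the same amount of L, once fifteen percent of what the Monday's run was charged with has turned into X, is the Monday's run faster, slower or alike (within a tenth)?
- X in the Thursday's run at 58 min, as a share of the L charged
- which of these the readings show (the product ties up the catalyst / the substrate pairs with itself / two substrates go astray together / nothing beyond the main steps / the product binds the substrate)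

- Overall: L + J -> X, with Q as catalyst.
- Constant volume, constant temperature.
- Bound and free are read together.
- "The second partner" is J.
- An order is taken over about fifteen percent of the charge, up and down.

I run Tuesday's flask in slow motion. L is the limiting reagent, with J charged at 3.00 times as much. In its first 12 min, 32.7% of its L turns. Friday's flask, with twice the J, has made 0.1018 M of X by then against Tuesday's 0.0981 M, which I read, coarsely because these readings already span a good part of the run, as an order in J of 0.0534. Sunday's flask, with half the L, has made 0.622 of Tuesday's X by that time, which I read, as coarsely, as an order in L of 0.685.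

The middle is where the pair speaks. Between 23 min and 35 min the L of Tuesday's flask falls from 53.8% to 42.5% of Tuesday's charge, at 0.00281 M/min. Monday's flask, in its first 12 min, takes L from 60.0% to 36.7% of that same charge, a span that brackets Tuesday's, at a mean of 0.00583 M/min. The ratio of these readings is 2.07; I keep it as the brake, the slowing at like L and J in the flask with 0.120 M more X.

At the end, at 58 min, Tuesday's flask still holds 27.8% of its L, and between its last two readings it makes X at 0.00202 M/min, which is 24.7% of its mean rate over the first 12 min. So I say Monday's run is faster and that the product ties up the catalyst.

For Thursday's flask I assume the rate goes with Q, which the earlier runs never varied, and that the brake follows X and not the clock. Then its 58 min count as 18.9 min on Tuesday's curve, which carries the brake at each X. Its halved J shortens that to 18.3 min, and a straight line between Tuesday's readings gives 40.4% of the L charged.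

The forecast gives an order in J of 0.06 (−0.03 to 0.2), an order in L of 0.6 (0.4 to 0.8), Monday's run faster, 40% (34% to 45%) for Thursday's flask, and the product ties up the catalyst, reasoning that “Monday is clearly faster, so product ties up the catalyst”. Mine, 0.0534 in J and 0.685 in L, differ a little from these.

The flask gives an order in J of 0.20, an order in L of 0.54, Monday's run faster, 39.5% for Thursday's flask, and the product ties up the catalyst.

    Q + L → QL (70.80 /M/min)
    QL + J → Wy (54.90 /M/min)
    Wy → X + Q (34.86 /min)
    Q + X ⇌ QX, settled at all times (27.20 /M)

Monday's run at like L goes 2.4 times as fast as Tuesday's, and with the binding of Q + X into QX taken away that ratio is 1.0. So the brake of 2.07 that I read is this binding, product inhibition. Thursday's flask holds 0.118 M of X at 58 min, close to the 0.120 M behind that brake. Without the binding it reaches 61.5% instead of 39.5%, a difference of 22 percentage points.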